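**Retrosynthetic overview**
1. Target 23 ⇐ Si–O cleavage of 22 ⇐ ring-closing metathesis of acyclic diene ester 21 (forms C4=C5, Z); the ten-membered carbocycle is the second and last ring formed.
2. 21 ⇐ alcohol 19 + aroyl chloride 20; 19 ⇐ syn-1,3-diol 16, whose two secondary hydroxyls are told apart by a lipase (O7 acetylation), then O9 silylation and deacetylation.
3. 16 ⇐ 1,3-syn reduction (sets C7) of β-hydroxy ketone 14 ⇐ Weinreb amide 12 + methallyl Grignard reagent 13 (C6–C7 bond).
4. 12 ⇐ anti-selective, Felkin-controlled aldol (C8–C9 bond; sets C8 and C9) of aryl isovalerate 9 with epoxy aldehyde 6.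
5. 6 ⇐ Sharpless asymmetric epoxidation of dienol 4 (oxirane is the first ring; C1 and C10 are the first stereocentres) ⇐ hex-1-en-5-yne 1.

Assumption: locants C1–C10/O11 are those of the target name (1R,4Z,7R,8S,9R,10R)-9-hydroxy-1,5-dimethyl-8-(propan-2-yl)-11-oxabicyclo[8.1.0]undec-4-en-7-yl 3,4,5-trimethoxybenzoate, and the five starting materials 1, 7, 8, 13 and 20 are taken as commercial.

**Route**

Step 1
Reactants: 1 hex-1-en-5-yne
Product: 4 (2E)-3-methylhepta-2,6-dien-1-ol, via alkenylalane 2 (not isolated), via lithium alkenylaluminate 3 (not isolated)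
Conditions: Me3Al (2 equiv), Cp2ZrCl2 (20 mol%), CH2Cl2, 0 °C to rt; then n-BuLi, THF, −78 °C; (CH2O)n, −78 °C to rt; dilute aq. HCl
Reagents that add atoms: trimethylaluminium, C[Al](C)C; formaldehyde (as paraformaldehyde), C=O
Why: Negishi zirconium-catalysed carboalumination adds CH3–Al syn across the terminal alkyne (methyl to the internal carbon), and the ate complex of the (E)-alkenylalane is hydroxymethylated with retention, while the isolated terminal alkene reacts far more slowly.

Step 2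
Reactants: 4 (2E)-3-methylhepta-2,6-dien-1-ol
Product: 5 [(2R,3R)-3-(but-3-en-1-yl)-3-methyloxiran-2-yl]methanol
Conditions: Ti(OiPr)4 (5 mol%), D-(−)-diethyl tartrate (6 mol%), t-BuOOH (2 equiv, decane), 4 Å molecular sieves, CH2Cl2, −20 °C
Reagents that add atoms: tert-butyl hydroperoxide, CC(C)(C)OO
Why: Catalytic Sharpless asymmetric epoxidation of an (E)-allylic alcohol; D-(−)-tartrate gives the (2R,3R)-epoxide (mirror image of the (2S,3S)-epoxide that L-(+)-tartrate gives with geraniol), setting C1 and C10 as the first stereocentres and leaving the unactivated terminal alkene untouched.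

Step 3
Reactants: 5 [(2R,3R)-3-(but-3-en-1-yl)-3-methyloxiran-2-yl]methanol
Product: 6 (2S,3R)-3-(but-3-en-1-yl)-3-methyloxirane-2-carbaldehyde
Conditions: nPr4N[RuO4] (5 mol%), N-methylmorpholine N-oxide (1.5 equiv), 4 Å molecular sieves, CH2Cl2, 0 °C to rt
Reagents that add atoms: none
Why: Ley–Griffith oxidation is neutral, so the sensitive α,β-epoxy aldehyde forms without epoxide opening or epimerisation (the descriptor at C2 changes only because the CIP priorities change).

Step 4
Reactants: 7 3-methylbutanoyl chloride; 8 2,6-dimethylphenol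
Product: 9 2,6-dimethylphenyl 3-methylbutanoate
Conditions: Et3N, DMAP (5 mol%), CH2Cl2, 0 °C to rt
Reagents that add atoms: none
Why: DMAP-catalysed acylation of the phenol gives the hindered aryl ester needed for a clean E(O)-enolate and later as an activated acyl donor.

Step 5
Reactants: 9 2,6-dimethylphenyl 3-methylbutanoate; 6 (2S,3R)-3-(but-3-en-1-yl)-3-methyloxirane-2-carbaldehyde
Product: 11 2,6-dimethylphenyl (2S,3R)-3-[(2R,3R)-3-(but-3-en-1-yl)-3-methyloxiran-2-yl]-3-hydroxy-2-(propan-2-yl)propanoate, via lithium enolate 10 (not isolated)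
Conditions: LiN(iPr)2 (1.3 equiv), 9 (1.3 equiv), THF, −78 °C, 45 min; then 6, −78 °C, 20 min; AcOH/THF quench at −78 °C
Reagents that add atoms: none
Why: Kinetic deprotonation of the aryl ester gives the E(O)-lithium enolate, which reacts through a Zimmerman–Traxler chair (anti aldol) on the Felkin–Anh/Cornforth face of the epoxy aldehyde (epoxide C–O anti to the incoming nucleophile), so C8 and C9 are set anti to each other with C9–OH erythro to the oxirane.

Step 6
Reactants: 11 aldol ester (2,6-dimethylphenyl (2S,3R)-3-hydroxy-2-isopropyl-3-oxiranylpropanoate)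
Product: 12 (2S,3R)-3-[(2R,3R)-3-(but-3-en-1-yl)-3-methyloxiran-2-yl]-3-hydroxy-N-methoxy-N-methyl-2-(propan-2-yl)propanamide
Conditions: MeNH(OMe)·HCl (1.6 equiv), iPrMgCl (4.2 equiv), THF, −20 to 0 °C; aq. NH4Cl
Reagents that add atoms: N,O-dimethylhydroxylamine hydrochloride, CNOC.Cl
Why: Aminolysis of the activated aryl ester by the chloromagnesium amide gives the Weinreb amide at low temperature, without epimerising C8 or disturbing the epoxide.

Step 7
Reactants: 12 Weinreb amide; 13 2-methylallylmagnesium chloride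
Product: 14 (5S,6R)-6-[(2R,3R)-3-(but-3-en-1-yl)-3-methyloxiran-2-yl]-6-hydroxy-2-methyl-5-(propan-2-yl)hex-1-en-4-one
Conditions: 13 (3 equiv), THF, −78 to −40 °C; aq. NH4Cl at −78 °C; used at once
Reagents that add atoms: none
Why: Weinreb ketone synthesis stops at mono-addition, and the β,γ-unsaturated ketone is released only on the cold, mildly acidic quench, so it neither conjugates nor epimerises at C8.

Step 8
Reactants: 14 β-hydroxy ketone
Product: 16 (4R,5R,6R)-6-[(2R,3R)-3-(but-3-en-1-yl)-3-methyloxiran-2-yl]-2-methyl-5-(propan-2-yl)hex-1-ene-4,6-diol, via boron chelate 15 (not isolated)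
Conditions: Et2BOMe (1.1 equiv), THF/MeOH (4:1), −78 °C; NaBH4, −78 °C; then repeated co-evaporation from MeOH
Reagents that add atoms: none
Why: Narasaka–Prasad reduction: in the six-membered boron chelate the isopropyl group and both chains are pseudo-equatorial and external hydride adds axially, giving the 1,3-syn diol and thus the anti,anti C7–C8–C9 triad (new C7 centre).

Step 9
Reactants: 16 syn-1,3-diol
Product: 17 (4R,5S,6R)-6-[(2R,3R)-3-(but-3-en-1-yl)-3-methyloxiran-2-yl]-6-hydroxy-2-methyl-5-(propan-2-yl)hex-1-en-4-yl acetate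
Conditions: immobilised Burkholderia cepacia lipase, vinyl acetate (5 equiv), t-BuOMe, 4 Å molecular sieves, 40 °C
Reagents that add atoms: vinyl acetate, C=COC(C)=O
Why: Lipase-catalysed irreversible transesterification acetylates only the future C7 hydroxyl, an (R)-carbinol with one CH2 and one large branched substituent (Kazlauskas rule), whereas the C9 hydroxyl sits between two bulky groups; the enzyme also leaves behind material of the minor enantiomeric series from step 2.

Step 10
Reactants: 17 mono-acetate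
Product: 18 (4R,5R,6R)-6-[(2R,3R)-3-(but-3-en-1-yl)-3-methyloxiran-2-yl]-2-methyl-5-(propan-2-yl)-6-[(triethylsilyl)oxy]hex-1-en-4-yl acetate
Conditions: Et3SiOTf (1.5 equiv), 2,6-lutidine (3 equiv), CH2Cl2, −78 °C
Reagents that add atoms: triethylsilyl trifluoromethanesulfonate, CC[Si](CC)(CC)OS(=O)(=O)C(F)(F)F
Why: The silyl triflate with a hindered pyridine base silylates the remaining hindered hydroxyl at −78 °C faster than it activates the epoxide, and the acetate is inert.

Step 11
Reactants: 18 acetate silyl ether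
Product: 19 (4R,5R,6R)-6-[(2R,3R)-3-(but-3-en-1-yl)-3-methyloxiran-2-yl]-2-methyl-5-(propan-2-yl)-6-[(triethylsilyl)oxy]hex-1-en-4-ol
Conditions: iBu2AlH (2.5 equiv), CH2Cl2, −78 °C; aq. potassium sodium tartrate
Reagents that add atoms: none
Why: Reductive ester cleavage at −78 °C frees O7 without a basic alkoxide in protic medium, which avoids 1,5-silyl migration and leaves the epoxide intact.

Step 12
Reactants: 19 alcohol; 20 3,4,5-trimethoxybenzoyl chloride
Product: 21 (4R,5R,6R)-6-[(2R,3R)-3-(but-3-en-1-yl)-3-methyloxiran-2-yl]-2-methyl-5-(propan-2-yl)-6-[(triethylsilyl)oxy]hex-1-en-4-yl 3,4,5-trimethoxybenzoate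
Conditions: 20 (1.5 equiv), Et3N (3 equiv), DMAP (1 equiv), CH2Cl2, 0 °C to rt
Reagents that add atoms: none
Why: DMAP-mediated acyl transfer esterifies the only free hydroxyl (O7) with retention at carbon.

Step 13
Reactants: 21 diene ester
Product: 22 (1R,4Z,7R,8R,9R,10R)-1,5-dimethyl-8-(propan-2-yl)-9-[(triethylsilyl)oxy]-11-oxabicyclo[8.1.0]undec-4-en-7-yl 3,4,5-trimethoxybenzoate
Conditions: second-generation Grubbs catalyst (H2IMes)(PCy3)Cl2Ru=CHPh (10 mol%), toluene (1 mM), 80 °C, argon sparge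
Reagents that add atoms: none
Why: Ring-closing metathesis between the monosubstituted alkene (initiation site) and the 1,1-disubstituted methallyl alkene closes the ten-membered ring with loss of ethene; the less strained cis (Z) trisubstituted ring olefin is expected, and no stereocentre is touched.

Step 14
Reactants: 22 macrocyclic silyl ether
Product: 23 (1R,4Z,7R,8S,9R,10R)-9-hydroxy-1,5-dimethyl-8-(propan-2-yl)-11-oxabicyclo[8.1.0]undec-4-en-7-yl 3,4,5-trimethoxybenzoate
Conditions: HF·pyridine, pyridine, THF, 0 °C to rt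
Reagents that add atoms: none
Why: Buffered fluoride-mediated Si–O cleavage removes the silyl ether under near-neutral conditions, so the trisubstituted epoxide is not opened and the ester does not migrate (the C8 descriptor changes from R to S only through CIP priorities).

**Compound list**
1 | hex-1-en-5-yne | C=CCCC#C | starting material
2 | dimethyl[(1E)-2-methylhexa-1,5-dien-1-yl]alumane (alkenylalane) | C=CCC/C(C)=C/[Al](C)C | intermediate
3 | lithium butyl(dimethyl)[(1E)-2-methylhexa-1,5-dien-1-yl]aluminate | [Li+].C=CCC/C(C)=C/[Al-](C)(C)CCCC | intermediate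
4 | (2E)-3-methylhepta-2,6-dien-1-ol | C=CCC/C(C)=C/CO | intermediate
5 | [(2R,3R)-3-(but-3-en-1-yl)-3-methyloxiran-2-yl]methanol | OC[C@H]1O[C@]1(C)CCC=C | intermediate
6 | (2S,3R)-3-(but-3-en-1-yl)-3-methyloxirane-2-carbaldehyde | O=C[C@H]1O[C@]1(C)CCC=C | intermediate
7 | 3-methylbutanoyl chloride | CC(C)CC(=O)Cl | starting material
8 | 2,6-dimethylphenol | Cc1cccc(C)c1O | starting material
9 | 2,6-dimethylphenyl 3-methylbutanoate | CC(C)CC(=O)Oc1c(C)cccc1C | intermediate
10 | lithium (1Z)-1-(2,6-dimethylphenoxy)-3-methylbut-1-en-1-olate (E(O)-enolate, O–Li trans to isopropyl) | [Li+].CC(C)/C=C(/[O-])Oc1c(C)cccc1C | intermediate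
11 | 2,6-dimethylphenyl (2S,3R)-3-[(2R,3R)-3-(but-3-en-1-yl)-3-methyloxiran-2-yl]-3-hydroxy-2-(propan-2-yl)propanoate | Cc1cccc(C)c1OC(=O)[C@@H](C(C)C)[C@@H](O)[C@H]2O[C@]2(C)CCC=C | intermediate
12 | (2S,3R)-3-[(2R,3R)-3-(but-3-en-1-yl)-3-methyloxiran-2-yl]-3-hydroxy-N-methoxy-N-methyl-2-(propan-2-yl)propanamide | CON(C)C(=O)[C@@H](C(C)C)[C@@H](O)[C@H]1O[C@]1(C)CCC=C | intermediate
13 | 2-methylallylmagnesium chloride | C=C(C)C[Mg]Cl | starting material
14 | (5S,6R)-6-[(2R,3R)-3-(but-3-en-1-yl)-3-methyloxiran-2-yl]-6-hydroxy-2-methyl-5-(propan-2-yl)hex-1-en-4-one | C=C(C)CC(=O)[C@@H](C(C)C)[C@@H](O)[C@H]1O[C@]1(C)CCC=C | intermediate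
15 | (5S,6R)-6-[(2R,3R)-3-(but-3-en-1-yl)-3-methyloxiran-2-yl]-6-[(diethylboranyl)oxy]-2-methyl-5-(propan-2-yl)hex-1-en-4-one (boron chelate) | C=C(C)CC(=O)[C@@H](C(C)C)[C@@H](OB(CC)CC)[C@H]1O[C@]1(C)CCC=C | intermediate
16 | (4R,5R,6R)-6-[(2R,3R)-3-(but-3-en-1-yl)-3-methyloxiran-2-yl]-2-methyl-5-(propan-2-yl)hex-1-ene-4,6-diol | C=C(C)C[C@@H](O)[C@@H](C(C)C)[C@@H](O)[C@H]1O[C@]1(C)CCC=C | intermediate
17 | (4R,5S,6R)-6-[(2R,3R)-3-(but-3-en-1-yl)-3-methyloxiran-2-yl]-6-hydroxy-2-methyl-5-(propan-2-yl)hex-1-en-4-yl acetate | C=C(C)C[C@@H](OC(C)=O)[C@@H](C(C)C)[C@@H](O)[C@H]1O[C@]1(C)CCC=C | intermediate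
18 | (4R,5R,6R)-6-[(2R,3R)-3-(but-3-en-1-yl)-3-methyloxiran-2-yl]-2-methyl-5-(propan-2-yl)-6-[(triethylsilyl)oxy]hex-1-en-4-yl acetate | C=C(C)C[C@@H](OC(C)=O)[C@@H](C(C)C)[C@@H](O[Si](CC)(CC)CC)[C@H]1O[C@]1(C)CCC=C | intermediate
19 | (4R,5R,6R)-6-[(2R,3R)-3-(but-3-en-1-yl)-3-methyloxiran-2-yl]-2-methyl-5-(propan-2-yl)-6-[(triethylsilyl)oxy]hex-1-en-4-ol | C=C(C)C[C@@H](O)[C@@H](C(C)C)[C@@H](O[Si](CC)(CC)CC)[C@H]1O[C@]1(C)CCC=C | intermediate
20 | 3,4,5-trimethoxybenzoyl chloride | COc1cc(C(=O)Cl)cc(OC)c1OC | starting material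
21 | (4R,5R,6R)-6-[(2R,3R)-3-(but-3-en-1-yl)-3-methyloxiran-2-yl]-2-methyl-5-(propan-2-yl)-6-[(triethylsilyl)oxy]hex-1-en-4-yl 3,4,5-trimethoxybenzoate | COc1cc(C(=O)O[C@H](CC(C)=C)[C@@H](C(C)C)[C@@H](O[Si](CC)(CC)CC)[C@H]2O[C@]2(C)CCC=C)cc(OC)c1OC | intermediate
22 | (1R,4Z,7R,8R,9R,10R)-1,5-dimethyl-8-(propan-2-yl)-9-[(triethylsilyl)oxy]-11-oxabicyclo[8.1.0]undec-4-en-7-yl 3,4,5-trimethoxybenzoate | COc1cc(C(=O)O[C@@H]2C/C(C)=C\CC[C@@]3(C)O[C@@H]3[C@H](O[Si](CC)(CC)CC)[C@@H]2C(C)C)cc(OC)c1OC | intermediate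
23 | (1R,4Z,7R,8S,9R,10R)-9-hydroxy-1,5-dimethyl-8-(propan-2-yl)-11-oxabicyclo[8.1.0]undec-4-en-7-yl 3,4,5-trimethoxybenzoate | COc1cc(C(=O)O[C@@H]2C/C(C)=C\CC[C@@]3(C)O[C@@H]3[C@H](O)[C@@H]2C(C)C)cc(OC)c1OC | target

**Step count**
Total: 14 steps. Longest linear sequence: 13 steps (1 → 4 → 5 → 6 → 11 → 12 → 14 → 16 → 17 → 18 → 19 → 21 → 22 → 23); step 4 is a one-step side branch.

**Three steps most likely to fail, with fallbacks**

Step 5 (aldol; two stereocentres rest on enolate geometry and on the Felkin bias of the epoxy aldehyde). The fallback sets out from 9 and 6 and comes back at 11. It replaces the kinetic lithium enolate by a boron-mediated soft-enolisation aldol. Ester 9 is enolised with (c-C6H11)2BOTf and Et3N in CH2Cl2 at −78 °C to the dicyclohexylboron E(O)-enolate F1. F1 adds to 6 through a tighter boron-centred chair, which usually gives higher anti and Felkin ratios, to give the boron aldolate F2. Work-up with H2O2 in pH 7 buffer/MeOH at 0 °C releases 11.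

Step 9 (lipase acetylation; the carbinol is hindered, so the enzyme may be slow or unselective). The fallback sets out from 16 and comes back at 21. It uses steric differentiation by a chemical acyl donor in place of the enzyme. Diol 16 is treated with 20 (1.05 equiv), 2,4,6-collidine and catalytic DMAP in CH2Cl2 at −40 °C; the less hindered, more nucleophilic O7 hydroxyl reacts first to give (4R,5S,6R)-6-[(2R,3R)-3-(but-3-en-1-yl)-3-methyloxiran-2-yl]-6-hydroxy-2-methyl-5-(propan-2-yl)hex-1-en-4-yl 3,4,5-trimethoxybenzoate F3. Silylation of F3 with Et3SiOTf/2,6-lutidine at −78 °C gives 21, bypassing 17–19.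

Step 13 (ring-closing metathesis; a ten-membered ring with a trisubstituted olefin may close slowly or as the E isomer). The fallback sets out from 21 and comes back at 22. It moves olefin-geometry control from the kinetic ring closure to a thermodynamic equilibration afterwards. If metathesis gives the trans ring olefin (1R,4E,7R,8R,9R,10R)-1,5-dimethyl-8-(propan-2-yl)-9-[(triethylsilyl)oxy]-11-oxabicyclo[8.1.0]undec-4-en-7-yl 3,4,5-trimethoxybenzoate F4, alone or mixed with 22, the material is equilibrated by reversible thiyl-radical addition (PhSSPh 20 mol%, 350 nm light, benzene, rt). This should converge on the less strained cis-cyclodecene 22, which is then purified and carried into step 14.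

**Further compounds**
F1 | step 5 | {[(1Z)-1-(2,6-dimethylphenoxy)-3-methylbut-1-en-1-yl]oxy}dicyclohexylborane (dicyclohexylboron E(O)-enolate of 9) | CC(C)/C=C(/OB(C1CCCCC1)C1CCCCC1)Oc1c(C)cccc1C
F2 | step 5 | 2,6-dimethylphenyl (2S,3R)-3-[(2R,3R)-3-(but-3-en-1-yl)-3-methyloxiran-2-yl]-3-[(dicyclohexylboranyl)oxy]-2-(propan-2-yl)propanoate (boron aldolate) | Cc1cccc(C)c1OC(=O)[C@@H](C(C)C)[C@@H](OB(C1CCCCC1)C1CCCCC1)[C@H]1O[C@]1(C)CCC=C
F3 | step 9 | (4R,5S,6R)-6-[(2R,3R)-3-(but-3-en-1-yl)-3-methyloxiran-2-yl]-6-hydroxy-2-methyl-5-(propan-2-yl)hex-1-en-4-yl 3,4,5-trimethoxybenzoate | COc1cc(C(=O)O[C@H](CC(C)=C)[C@@H](C(C)C)[C@@H](O)[C@H]2O[C@]2(C)CCC=C)cc(OC)c1OC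
F4 | step 13 | (1R,4E,7R,8R,9R,10R)-1,5-dimethyl-8-(propan-2-yl)-9-[(triethylsilyl)oxy]-11-oxabicyclo[8.1.0]undec-4-en-7-yl 3,4,5-trimethoxybenzoate | COc1cc(C(=O)O[C@@H]2C/C(C)=C/CC[C@@]3(C)O[C@@H]3[C@H](O[Si](CC)(CC)CC)[C@@H]2C(C)C)cc(OC)c1OC
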